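# Proposed total synthesis of CNP0174045.1 (33) by double asymmetric hydroxymethylation of a 1,4-bis(silyloxy)diene

## The problem

Target 33 is a tetra-aryl lignan built on a cis-fused 3,7-dioxabicyclo[3.3.0]octane (furofuran) core in which C1 and C5 are the bridgeheads, C2 and C6 the benzylic carbons and C4 and C8 the methylenes. C2 carries guaiacyl ring B, which bears ortho to its phenol an (S)-CH(CH2OH)–C(=O)–aryl (ring D) arm, and C6 carries ring C, which is fused to a cis-2-aryl (ring E)-3-hydroxymethyl-2,3-dihydrobenzofuran.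

The seven stereocentres fall into three clusters, four in the core (1R,2S,5R,6S, both aryl groups exo), two in the dihydrobenzofuran (2S,3S, the less stable cis arrangement) and one α to the ketone, and the clusters are too far apart to control one another, so each needs its own source of absolute configuration. Within the core, however, the bridgeheads can dictate C2 and C6, because ring closure under ionising conditions puts the aryl groups on the convex face.

The α-aryl β-hydroxy ketone is the most fragile element: it can enolise, lose formaldehyde by retro-aldol reaction, dehydrate, or cyclodehydrate with the neighbouring phenol. The cis-dihydrobenzofuran and the benzylic ethers of the core open under acid once their para-phenols are free, every benzylic C–O bond is at risk under hydrogenolysis, and rings B and C, which are almost identical in constitution, must be differentiated from the first step.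

The enabling feature is that C4 and C8 sit on the adjacent bridgeheads C5 and C1, each α to a benzylic carbon (C6, C2) that can be written as a ketone. The core is therefore a masked (2R,3R)-2,3-bis(hydroxymethyl)-1,4-diaryl-butane-1,4-dione whose two C–CH2OH bonds can both come from formaldehyde.

## Retrosynthesis

**Unmasking and ketone (33 ⇐ 32 ⇐ 31).** No skeletal bond is cut: five silyl ethers and the carbonyl oxidation level are removed. The labile α-stereocentre should exist next to a ketone only in the last two operations, so the ketone is derived from secondary benzylic alcohol 31 by neutral oxidation. Making it by acylation would expose the centre to basic organometallics. The forward steps must oxidise and desilylate without enolisation.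

**Keto arm (31 ⇐ 30 ⇐ 29 ⇐ 27 + 28).** The bond between the α-carbon and the carbinol carbon is cut as an auxiliary-controlled syn aldol between arylacetyl imide 27 and silylated vanillin 28. The auxiliary fixes the α-centre, the carbinol centre is sacrificial, and wrong isomers are separable while the auxiliary is attached. Cutting Cα–CH2OH instead (hydroxymethylation of a deoxybenzoin) would create the centre directly beside the ketone with no chance of purification. The precursor loses ring D, two stereocentres and the whole oxidation-state problem.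

**Arylacetic acid (27 ⇐ 24 ⇐ 23 ⇐ 22).** The C=C bond of an allyl group is cleaved to give the acid. Allyl is chosen because it is inert to every core-forming reagent and comes from vanillin by a Claisen rearrangement.

**Dihydrobenzofuran (22 ⇐ 21 ⇐ 20 ⇐ 19 ⇐ 18 ⇐ 17).** The C2–C3 bond of the dihydrobenzofuran is cut as a dirhodium carbenoid insertion into the benzylic C–H bond of an aryl benzyl ether. The ring C–CH2 bond is then cut as a Negishi-type coupling of bromide 17. Closing O1–C2 by ionisation would give the trans isomer; the insertion is kinetically cis and catalyst-controlled. The benzyl group that becomes ring E and C2 is carried from the start with its phenol as a pivalate, which makes the benzyl ether acid-stable and is removed in the same reduction that forms the CH2OH group.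

**Core (17 ⇐ 16 ⇐ 15).** C2–O3 and C6–O7 are cut. Reducing diketone diol 15 to tetraol 16 and closing under ionising conditions is stereoconvergent at C2/C6, so only the two bridgeheads need to be set beforehand. The precursor is acyclic with two stereocentres.

**Key disconnection (15 ⇐ 12 + 2 × 13).** C4–C5 and C8–C1 are cut to bis(silyl enol ether) 12 and two molecules of formaldehyde 13. This removes both remaining stereocentres and leaves an achiral diene. The forward reaction must add formaldehyde twice with the same catalyst-controlled facial sense.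

**Diketone (12 ⇐ 11 ⇐ 10 + 6).** The bond between the ring C acyl carbon and its α-methylene is cut as a Stetter reaction of aldehyde 10 with aryl vinyl ketone 6. The two differently substituted rings are joined in one step without enolate chemistry.

**Fragments (10 ⇐ 8 + 9; 8 ⇐ 7 ⇐ 1; 6 ⇐ 5 ⇐ 4 ⇐ 3 ⇐ 2 ⇐ 1).** The benzyl aryl ether bond is cut as a Mitsunobu reaction of 5-bromovanillin 9 with benzyl alcohol 8. The allyl group goes back to O-allyl vanillin 2. Everything derives from vanillin 1, bromovanillin 9 and formaldehyde 13.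

## Roads not taken

Alternative 1: Wolff ring contraction of a 3-diazoflavanone.
- Cut: the C3–C3a bond of the dihydrobenzofuran, which is derived from a six-membered chromanone.
- Forward key step: irradiation of (2R)-6-bromo-3-diazo-8-methoxy-2-(silyloxyaryl)chroman-4-one A1 in methanol expels dinitrogen and the aryl carbon migrates from the carbonyl carbon to C3. The solvent adds to the resulting C=C=O unit and C3 is protonated anti to the C2 aryl group, giving the cis methyl ester A2 with the bromine in place.
- Merits: the contra-thermodynamic cis relationship is set by the substrate without a chiral catalyst, and the bromine is a ready handle.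
- Weak points: it solves only one of three stereo-clusters. The absolute configuration at C2 of A1 has to be set before the diazo group is introduced, and the pyranone ring of A1 can open reversibly by retro-oxa-Michael reaction under the basic conditions of diazo transfer, which racemises C2. The furofuran and keto arm would then have to be built on A2 in a long linear sequence that exposes the epimerisable cis unit to the acid of core formation.
- Comparison: for cis selectivity alone this road is as good as the insertion in step 16, or better. The chosen plan answers with an insertion that is also kinetically cis and sets absolute configuration by catalyst on a substrate class with direct precedent, and it reaches the core in three steps from a diketone.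

Alternative 2: double Friedel–Crafts arylation of a chiral bis-oxocarbenium.
- Cut: both aryl–C2 and aryl–C6 bonds.
- Forward key step: BF3·OEt2 ionises both acetates of the bis-lactol diacetate A3 in turn, and each bicyclic oxocarbenium ion is attacked on its convex face by the para carbon of 2-allyl-6-methoxyphenol A4 to give 5,5'-diallylpinoresinol A5 in one operation.
- Merits: the shortest path to the core; exo,exo geometry follows from convex attack; the phenols need no protection.
- Weak points: A5 is C2-symmetric, while the target needs two different arms, so the two identical allyl/phenol pairs could only be differentiated statistically. O-attack versus C-attack on the oxocarbenium and the enantioselective supply of A3 are further burdens.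
- Comparison: this road is better in step count to the furofuran and uses no unproven reaction. The chosen plan offers rings that are differentiated from the first step (bromide against allyl, benzyl ether against silyl ether), so no statistical step is needed, and absolute configuration from a catalytic step.

Alternative 3: titanocene epoxide radical–polar cascade.
- Cut: C1–C5 and C2–O3.
- Forward key step: Cp2TiCl (trivalent titanium) opens the terminal epoxide of the epoxy cinnamyl ether A6 to a radical at C5, which adds 5-exo to the cinnamyl alkene. Iodine then lets the titanium alkoxide on C4 close onto benzylic C2, giving the bromo furofuran A7 with the silylated dihydrobenzofuran already in place.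
- Merits: convergent, unsymmetrical by design, neutral conditions, and the core is formed late, so the dihydrobenzofuran never meets the acid of a cationic closure.
- Weak points: the single stereocentre C6 of A6 must control three new centres (C5, C1, C2), and the closing step at C2 can give exo/endo mixtures. The titanium reagent is used in excess. C6 is an ionisable para-oxygenated benzylic ether that must be made enantiopure. The cis-dihydrobenzofuran still has to be made beforehand by some other method.
- Comparison: this road is as good or better in convergence and in sparing the dihydrobenzofuran. The chosen plan offers catalytic creation of both bridgeheads with statistical enrichment of the homochiral product, and a ring closure that rejects the wrong diastereomer.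

Key step: step 11

Abbreviations used in names: ArB = 3-allyl-5-methoxy-4-(triisopropylsilyloxy)phenyl; ArC = 3-bromo-5-methoxy-4-{[3-methoxy-4-(pivaloyloxy)benzyl]oxy}phenyl; core = (1R,2S,5R,6S)-3,7-dioxabicyclo[3.3.0]octane with ring B on C2 and ring C on C6.

Assumption: the sense of induction of the scandium–bipyridine catalyst (step 11) and of Rh2(R-PTTL)4 (step 16) is taken to follow that of simple aryl ketone enol silanes and 2-benzyloxyphenyl diazoacetates; if either is opposite, the mirror-image ligand is used with no other change.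

## Route

Step 1
Reactants: 1 vanillin
Product: 2 4-(allyloxy)-3-methoxybenzaldehyde
Conditions: allyl bromide, K2CO3, DMF, rt
Reagents that add atoms: allyl bromide, C=CCBr
Why: Williamson ether synthesis on an acidic para-formyl phenol; O-alkylation is the only course.

Step 2
Reactants: 2 4-(allyloxy)-3-methoxybenzaldehyde
Product: 3 5-allylvanillin (3-allyl-4-hydroxy-5-methoxybenzaldehyde)
Conditions: neat, 200 °C
Reagents that add atoms: none
Why: Aromatic Claisen rearrangement; only one ortho position is free, so the allyl group is delivered to C5 alone.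

Step 3
Reactants: 3 5-allylvanillin
Product: 4 3-allyl-5-methoxy-4-(triisopropylsilyloxy)benzaldehyde
Conditions: TIPSOTf, 2,6-lutidine, CH2Cl2, 0 °C to rt
Reagents that add atoms: triisopropylsilyl triflate, CC(C)[Si](C(C)C)(C(C)C)OS(=O)(=O)C(F)(F)F
Why: Silylation of a hindered phenol with the triflate; the bulky silyl ether is chosen to last until the final fluoride step.

Step 4
Reactants: 4 3-allyl-5-methoxy-4-(triisopropylsilyloxy)benzaldehyde
Product: 5 rac-1-ArB-prop-2-en-1-ol
Conditions: CH2=CHMgBr, THF, −78 to 0 °C; aq. NH4Cl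
Reagents that add atoms: vinylmagnesium bromide, C=C[Mg]Br
Why: Grignard 1,2-addition to an aryl aldehyde; the carbinol centre is removed in the next step, so it is left racemic.

Step 5
Reactants: 5 rac-1-ArB-prop-2-en-1-ol
Product: 6 1-ArB-prop-2-en-1-one (aryl vinyl ketone)
Conditions: activated MnO2, CH2Cl2, rt
Reagents that add atoms: none
Why: Selective MnO2 oxidation of a doubly activated (benzylic and allylic) alcohol; the polymerisable enone is used at once.

Step 6
Reactants: 1 vanillin
Product: 7 4-formyl-2-methoxyphenyl pivalate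
Conditions: PivCl, Et3N, DMAP (cat.), CH2Cl2, 0 °C to rt
Reagents that add atoms: pivaloyl chloride, CC(C)(C)C(=O)Cl
Why: Acylation of the phenol; the acyloxy group later keeps the derived benzyl ether from ionising in acid and carries no α-hydrogen that could be silylated in step 10.

Step 7
Reactants: 7 4-formyl-2-methoxyphenyl pivalate
Product: 8 4-(hydroxymethyl)-2-methoxyphenyl pivalate
Conditions: NaBH4, THF/MeOH, 0 °C
Reagents that add atoms: none
Why: Chemoselective borohydride reduction of the aldehyde beside a hindered aryl ester.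

Step 8
Reactants: 8 4-(hydroxymethyl)-2-methoxyphenyl pivalate; 9 5-bromovanillin
Product: 10 3-bromo-5-methoxy-4-{[3-methoxy-4-(pivaloyloxy)benzyl]oxy}benzaldehyde (ArC–CHO)
Conditions: PPh3, DIAD, THF, 0 °C to rt
Reagents that add atoms: none
Why: Mitsunobu etherification of a primary benzylic alcohol with an acidic phenol; it avoids a labile benzyl halide and installs at the outset the benzyl group that later becomes C2 and ring E of the dihydrobenzofuran.

Step 9
Reactants: 10 ArC–CHO; 6 1-ArB-prop-2-en-1-one
Product: 11 1-ArC-4-ArB-butane-1,4-dione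
Conditions: 3-benzyl-5-(2-hydroxyethyl)-4-methylthiazolium chloride (20 mol%), Et3N, 1,4-dioxane, 70 °C
Reagents that add atoms: none
Why: Stetter reaction: the thiazolylidene converts aldehyde 10 (the more electrophilic partner, because of bromine and the acyloxybenzyl ether) into an acyl anion equivalent that adds 1,4 to enone 6; this is established for alkoxy-substituted benzaldehydes and aryl vinyl ketones.

Step 10
Reactants: 11 1-ArC-4-ArB-butane-1,4-dione
Product: 12 (1Z,3Z)-1-ArC-4-ArB-1,4-bis(trimethylsilyloxy)buta-1,3-diene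
Conditions: TMSOTf (2.4 equiv), Et3N (3.5 equiv), CH2Cl2, 0 °C; non-aqueous work-up
Reagents that add atoms: trimethylsilyl triflate, C[Si](C)(C)OS(=O)(=O)C(F)(F)F
Why: Soft enolisation of both aryl ketones towards their only α-methylene groups; aryl alkyl ketones give the Z enol silanes under these equilibrating conditions, and the excess amine suppresses acid-induced furan formation.

Step 11
Reactants: 12 (1Z,3Z)-bis(silyloxy)diene; 13 formaldehyde (37% aqueous, 10 equiv)
Product: 15 (2R,3R)-1-ArC-4-ArB-2,3-bis(hydroxymethyl)butane-1,4-dione, via mono-hydroxymethyl enol silane 14 (not isolated)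
Conditions: Sc(OTf)3 (20 mol%), (R,R)-6,6'-bis(1-hydroxy-2,2-dimethylpropyl)-2,2'-bipyridine (24 mol%), DME/H2O 9:1, −20 °C; cold extractive work-up, used at once
Reagents that add atoms: none
Why: Proposed new method: each Z enol silane terminus (diene carbons C2 and C3) adds through an open Mukaiyama aldol transition state to formaldehyde bound to the chiral trivalent-scandium–bipyridine-diol complex, and water hydrolyses the silyl oxocarbenium ion formed at that terminus, so the first addition gives 14 (drawn for the more electron-rich ring B enol silane reacting first) with the second enol silane untouched, and the second gives 15. The closest known reaction type is the catalytic enantioselective hydroxymethylation of single silyl enol ethers of aryl ketones with aqueous formaldehyde under the same catalyst, which has not been applied twice to a 1,4-bis(silyloxy)diene. No ring is closed. Both new stereocentres (the future bridgeheads C1 and C5) are set by the catalyst, which selects the same enantioface of each Z aryl enol silane, so two like events give the R,R isomer. The step needs site selectivity, face selectivity and chemoselectivity: the Z,Z geometry turns both silyloxy groups inward, which blocks the s-cis conformer and any hetero-Diels–Alder path, so the diene behaves as two separate enol ethers. The second addition gives the homochiral product as long as catalyst control outweighs the bias of the new neighbouring centre; one mismatch gives the heterochiral diol, which cannot form the cis-fused bicycle in step 13 and is removed there, while the enantiomeric purity of the R,R isomer should rise statistically because its mirror image requires two errors. Low temperature and immediate reduction keep the β-hydroxy ketones from epimerising, dehydrating or closing to lactols and furans.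

Step 12
Reactants: 15 (2R,3R)-diketone diol
Product: 16 (2R,3R)-1-ArC-4-ArB-2,3-bis(hydroxymethyl)butane-1,4-diol (epimer mixture at C1 and C4)
Conditions: NaBH4, CeCl3·7H2O, MeOH/THF, −40 to 0 °C
Reagents that add atoms: none
Why: Luche reduction: the cerium salt speeds 1,2-reduction of the electron-rich aryl ketones and keeps the medium nearly neutral, so the α-centres are not enolised; the carbinol configuration need not be controlled because it is erased in step 13.

Step 13
Reactants: 16 (2R,3R)-tetraol
Product: 17 (1R,2S,5R,6S)-2-ArB-6-ArC-3,7-dioxabicyclo[3.3.0]octane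
Conditions: BF3·OEt2 (0.5 equiv), 4 Å molecular sieves, CH2Cl2, −20 to 0 °C
Reagents that add atoms: none
Why: Acid-mediated double cyclodehydration through para-oxygenated benzylic cations, each trapped 5-exo by the hydroxymethyl group on the distal bridgehead. The bridgeheads fix the cis ring fusion and the aryl groups take the convex (exo) positions, so C2 and C6 are set stereoconvergently from either carbinol epimer. Only the homochiral tetraol can form the bicycle, and the acyloxybenzyl ether, aryl silyl ether, allyl group and bromide are inert.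

Step 14
Reactants: 17 bromo furofuran
Product: 18 methyl arylacetate (17 with Br replaced by CH2CO2Me)
Conditions: BrZnCH2CO2Me (from BrCH2CO2Me and zinc dust), Pd2(dba)3 (2.5 mol%), XPhos (10 mol%), THF, 60 °C
Reagents that add atoms: (2-methoxy-2-oxoethyl)zinc bromide, COC(=O)C[Zn]Br
Why: Negishi-type coupling of a Reformatsky reagent with an aryl bromide under zerovalent palladium; the neutral zinc enolate leaves the pivalate, silyl ether and allyl group alone.

Step 15
Reactants: 18 methyl arylacetate
Product: 19 methyl aryldiazoacetate (18 with CH2 replaced by C=N2)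
Conditions: p-ABSA, DBU, MeCN, 0 °C to rt
Reagents that add atoms: 4-acetamidobenzenesulfonyl azide, CC(=O)Nc1ccc(cc1)S(=O)(=O)N=[N+]=[N-]
Why: Regitz diazo transfer to the benzylic ester position, the only sufficiently acidic C–H in the molecule.

Step 16
Reactants: 19 methyl aryldiazoacetate
Product: 20 cis-dihydrobenzofuran ester (core C6 bound to C5 of methyl (2S,3R)-7-methoxy-2-[3-methoxy-4-(pivaloyloxy)phenyl]-2,3-dihydrobenzofuran-3-carboxylate)
Conditions: Rh2(R-PTTL)4 (1 mol%), toluene, −60 °C
Reagents that add atoms: none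
Why: Intramolecular 1,5 C–H insertion of a donor/acceptor carbenoid of divalent rhodium into the benzylic C–H bond of the ortho benzyl ether, known for 2-benzyloxyphenyl diazoacetates to give cis-2-aryl-2,3-dihydrobenzofuran-3-carboxylates. The concerted insertion sets C2 and C3 cis under kinetic control, and the chiral carboxylate ligands select the diastereotopic hydrogen. Five-ring formation at an oxygen-activated benzylic C–H outruns any reaction at the remote allyl group.

Step 17
Reactants: 20 cis-dihydrobenzofuran ester
Product: 21 diol (20 with CO2Me reduced to CH2OH and the pivalate cleaved to the ring E phenol; dihydrobenzofuran 2S,3S)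
Conditions: i-Bu2AlH (6 equiv), CH2Cl2, −78 to −20 °C; aq. potassium sodium tartrate
Reagents that add atoms: none
Why: Non-basic hydride reduction of the ester removes the epimerisable position before any base is used, and the same reagent cleaves the aryl pivalate, whose protective role ended with step 13.

Step 18
Reactants: 21 diol
Product: 22 bis(tert-butyldimethylsilyl) ether of 21 (CH2OTBS and ring E OTBS)
Conditions: TBSCl (3 equiv), imidazole, DMF, rt
Reagents that add atoms: tert-butyldimethylsilyl chloride, CC(C)(C)[Si](C)(C)Cl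
Why: Standard silylation of a primary alcohol and a phenol; both groups are fluoride-labile for the final step and keep the para-hydroxybenzylic ether of the dihydrobenzofuran from opening.

Step 19
Reactants: 22 allyl arene
Product: 23 arylacetaldehyde (22 with CH2CH=CH2 replaced by CH2CHO)
Conditions: OsO4 (2 mol%), NaIO4, 2,6-lutidine, 1,4-dioxane/H2O 3:1, rt
Reagents that add atoms: osmium tetroxide, O=[Os](=O)(=O)=O; sodium periodate, [Na+].[O-]I(=O)(=O)=O
Why: Lemieux–Johnson cleavage of the only alkene; it avoids ozone on four electron-rich arenes, and the lutidine suppresses over-oxidation.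

Step 20
Reactants: 23 arylacetaldehyde
Product: 24 arylacetic acid (23 with CHO oxidised to CO2H)
Conditions: NaClO2, NaH2PO4, 2-methyl-2-butene, t-BuOH/H2O, 0 °C to rt
Reagents that add atoms: sodium chlorite, [Na+].[O-]Cl=O
Why: Pinnick oxidation; the alkene scavenger removes hypochlorite before it can chlorinate the arenes.

Step 21
Reactants: 24 arylacetic acid; 25 (R)-4-benzyloxazolidin-2-one
Product: 27 (R)-4-benzyl-3-(arylacetyl)oxazolidin-2-one, via mixed pivalic anhydride 26 (not isolated)
Conditions: PivCl, Et3N, THF, −20 °C; then 25, LiCl, rt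
Reagents that add atoms: none
Why: One-flask N-acylation through the mixed anhydride with lithium chloride activation; no strong base touches the substrate.

Step 22
Reactants: 1 vanillin
Product: 28 4-(tert-butyldimethylsilyloxy)-3-methoxybenzaldehyde
Conditions: TBSCl, imidazole, CH2Cl2, rt
Reagents that add atoms: tert-butyldimethylsilyl chloride, CC(C)(C)[Si](C)(C)Cl
Why: Routine phenol silylation to give the ring D aldehyde.

Step 23
Reactants: 27 arylacetyl imide; 28 silylated vanillin
Product: 29 syn-aldol adduct, (R)-4-benzyl-3-[(2R,3R)-3-hydroxy-2-(ring B aryl)-3-(ring D aryl)propanoyl]oxazolidin-2-one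
Conditions: n-Bu2BOTf, i-Pr2NEt, CH2Cl2, −78 to 0 °C; then 28, −78 to 0 °C; pH 7 buffer, MeOH, 30% H2O2, 0 °C
Reagents that add atoms: none
Why: Evans syn aldol: the Z boron enolate reacts through a closed chair transition state with the auxiliary carbonyl turned away, so the benzyl group of the (R)-auxiliary fixes the α-centre (2R here, which becomes S once the carbinol carbon is the ketone). The reaction is established for arylacetyl imides with aryl aldehydes.

Step 24
Reactants: 29 syn-aldol adduct
Product: 30 (1R,2S)-1-(ring D aryl)-2-(ring B aryl)propane-1,3-diol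
Conditions: LiBH4, MeOH (1 equiv), THF, 0 °C
Reagents that add atoms: none
Why: Reductive removal of the auxiliary from the imide carbonyl, which is far more reactive than any other group present; the short, cold reaction limits retro-aldol cleavage.

Step 25
Reactants: 30 1,3-diol
Product: 31 primary tert-butyldimethylsilyl ether of 30 (secondary benzylic OH free)
Conditions: TBSCl (1.1 equiv), imidazole, CH2Cl2, 0 °C
Reagents that add atoms: tert-butyldimethylsilyl chloride, CC(C)(C)[Si](C)(C)Cl
Why: Steric differentiation of a primary from a hindered secondary benzylic hydroxyl.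

Step 26
Reactants: 31 secondary alcohol
Product: 32 fully silylated (S)-ketone
Conditions: Dess–Martin periodinane, NaHCO3, CH2Cl2, 0 °C to rt
Reagents that add atoms: none
Why: Buffered, non-basic oxidation of the benzylic alcohol; the α-centre is not enolised, and the silylated β-oxygen cannot leave by retro-aldol reaction.

Step 27
Reactants: 32 fully silylated ketone
Product: 33 target CNP0174045.1
Conditions: TBAF, AcOH (1:1), THF, 0 °C to rt
Reagents that add atoms: none
Why: Global cleavage of three aryl and two primary alkyl silyl ethers with acetic acid-buffered fluoride, which keeps phenoxide and alkoxide basicity low enough to spare the α-aryl β-hydroxy ketone and the cis-dihydrobenzofuran.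

## Compound list

1 | vanillin | O=Cc1ccc(O)c(OC)c1 | starting material
2 | 4-(allyloxy)-3-methoxybenzaldehyde | O=Cc1ccc(OCC=C)c(OC)c1 | intermediate
3 | 3-allyl-4-hydroxy-5-methoxybenzaldehyde | O=Cc1cc(CC=C)c(O)c(OC)c1 | intermediate
4 | 3-allyl-5-methoxy-4-(triisopropylsilyloxy)benzaldehyde | O=Cc1cc(CC=C)c(O[Si](C(C)C)(C(C)C)C(C)C)c(OC)c1 | intermediate
5 | rac-1-ArB-prop-2-en-1-ol | C=CC(O)c1cc(CC=C)c(O[Si](C(C)C)(C(C)C)C(C)C)c(OC)c1 | intermediate
6 | 1-ArB-prop-2-en-1-one | C=CC(=O)c1cc(CC=C)c(O[Si](C(C)C)(C(C)C)C(C)C)c(OC)c1 | intermediate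
7 | 4-formyl-2-methoxyphenyl pivalate | O=Cc1ccc(OC(=O)C(C)(C)C)c(OC)c1 | intermediate
8 | 4-(hydroxymethyl)-2-methoxyphenyl pivalate | OCc1ccc(OC(=O)C(C)(C)C)c(OC)c1 | intermediate
9 | 5-bromovanillin | O=Cc1cc(Br)c(O)c(OC)c1 | starting material
10 | 3-bromo-5-methoxy-4-{[3-methoxy-4-(pivaloyloxy)benzyl]oxy}benzaldehyde | O=Cc1cc(Br)c(OCc2ccc(OC(=O)C(C)(C)C)c(OC)c2)c(OC)c1 | intermediate
11 | 1-ArC-4-ArB-butane-1,4-dione | O=C(CCC(=O)c1cc(CC=C)c(O[Si](C(C)C)(C(C)C)C(C)C)c(OC)c1)c1cc(Br)c(OCc2ccc(OC(=O)C(C)(C)C)c(OC)c2)c(OC)c1 | intermediate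
12 | (1Z,3Z)-1-ArC-4-ArB-1,4-bis(trimethylsilyloxy)buta-1,3-diene | C[Si](C)(C)O/C(c1cc(Br)c(OCc2ccc(OC(=O)C(C)(C)C)c(OC)c2)c(OC)c1)=C\C=C(/O[Si](C)(C)C)c1cc(CC=C)c(O[Si](C(C)C)(C(C)C)C(C)C)c(OC)c1 | intermediate
13 | formaldehyde | C=O | starting material
14 | (2R,3Z)-1-ArB-4-ArC-2-(hydroxymethyl)-4-(trimethylsilyloxy)but-3-en-1-one | C[Si](C)(C)O/C(c1cc(Br)c(OCc2ccc(OC(=O)C(C)(C)C)c(OC)c2)c(OC)c1)=C\[C@H](CO)C(=O)c1cc(CC=C)c(O[Si](C(C)C)(C(C)C)C(C)C)c(OC)c1 | intermediate
15 | (2R,3R)-1-ArC-4-ArB-2,3-bis(hydroxymethyl)butane-1,4-dione | O=C(c1cc(Br)c(OCc2ccc(OC(=O)C(C)(C)C)c(OC)c2)c(OC)c1)[C@@H](CO)[C@H](CO)C(=O)c1cc(CC=C)c(O[Si](C(C)C)(C(C)C)C(C)C)c(OC)c1 | intermediate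
16 | (2R,3R)-1-ArC-4-ArB-2,3-bis(hydroxymethyl)butane-1,4-diol, epimer mixture at C1 and C4 | OC(c1cc(Br)c(OCc2ccc(OC(=O)C(C)(C)C)c(OC)c2)c(OC)c1)[C@@H](CO)[C@H](CO)C(O)c1cc(CC=C)c(O[Si](C(C)C)(C(C)C)C(C)C)c(OC)c1 | intermediate
17 | (1R,2S,5R,6S)-2-ArB-6-ArC-3,7-dioxabicyclo[3.3.0]octane | C=CCc1cc([C@H]2OC[C@H]3[C@@H]2CO[C@@H]3c2cc(OC)c(OCc3ccc(OC(=O)C(C)(C)C)c(OC)c3)c(Br)c2)cc(OC)c1O[Si](C(C)C)(C(C)C)C(C)C | intermediate
18 | 17 with Br replaced by CH2CO2Me | C=CCc1cc([C@H]2OC[C@H]3[C@@H]2CO[C@@H]3c2cc(OC)c(OCc3ccc(OC(=O)C(C)(C)C)c(OC)c3)c(CC(=O)OC)c2)cc(OC)c1O[Si](C(C)C)(C(C)C)C(C)C | intermediate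
19 | 17 with Br replaced by C(=N2)CO2Me | C=CCc1cc([C@H]2OC[C@H]3[C@@H]2CO[C@@H]3c2cc(OC)c(OCc3ccc(OC(=O)C(C)(C)C)c(OC)c3)c(C(=[N+]=[N-])C(=O)OC)c2)cc(OC)c1O[Si](C(C)C)(C(C)C)C(C)C | intermediate
20 | core with ArB on C2 and, on C6, C5 of methyl (2S,3R)-7-methoxy-2-[3-methoxy-4-(pivaloyloxy)phenyl]-2,3-dihydrobenzofuran-3-carboxylate (cis) | C=CCc1cc([C@H]2OC[C@H]3[C@@H]2CO[C@@H]3c2cc(OC)c3c(c2)[C@@H](C(=O)OC)[C@@H](c2ccc(OC(=O)C(C)(C)C)c(OC)c2)O3)cc(OC)c1O[Si](C(C)C)(C(C)C)C(C)C | intermediate
21 | as 20 with (2S,3S)-3-hydroxymethyl and free ring E phenol | C=CCc1cc([C@H]2OC[C@H]3[C@@H]2CO[C@@H]3c2cc(OC)c3c(c2)[C@@H](CO)[C@@H](c2ccc(O)c(OC)c2)O3)cc(OC)c1O[Si](C(C)C)(C(C)C)C(C)C | intermediate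
22 | bis(tert-butyldimethylsilyl) ether of 21 | C=CCc1cc([C@H]2OC[C@H]3[C@@H]2CO[C@@H]3c2cc(OC)c3c(c2)[C@@H](CO[Si](C)(C)C(C)(C)C)[C@@H](c2ccc(O[Si](C)(C)C(C)(C)C)c(OC)c2)O3)cc(OC)c1O[Si](C(C)C)(C(C)C)C(C)C | intermediate
23 | 22 with the allyl group replaced by CH2CHO | O=CCc1cc([C@H]2OC[C@H]3[C@@H]2CO[C@@H]3c2cc(OC)c3c(c2)[C@@H](CO[Si](C)(C)C(C)(C)C)[C@@H](c2ccc(O[Si](C)(C)C(C)(C)C)c(OC)c2)O3)cc(OC)c1O[Si](C(C)C)(C(C)C)C(C)C | intermediate
24 | 22 with the allyl group replaced by CH2CO2H | OC(=O)Cc1cc([C@H]2OC[C@H]3[C@@H]2CO[C@@H]3c2cc(OC)c3c(c2)[C@@H](CO[Si](C)(C)C(C)(C)C)[C@@H](c2ccc(O[Si](C)(C)C(C)(C)C)c(OC)c2)O3)cc(OC)c1O[Si](C(C)C)(C(C)C)C(C)C | intermediate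
25 | (R)-4-benzyloxazolidin-2-one | O=C1OC[C@@H](Cc2ccccc2)N1 | starting material
26 | mixed anhydride of 24 with pivalic acid | CC(C)(C)C(=O)OC(=O)Cc1cc([C@H]2OC[C@H]3[C@@H]2CO[C@@H]3c2cc(OC)c3c(c2)[C@@H](CO[Si](C)(C)C(C)(C)C)[C@@H](c2ccc(O[Si](C)(C)C(C)(C)C)c(OC)c2)O3)cc(OC)c1O[Si](C(C)C)(C(C)C)C(C)C | intermediate
27 | (R)-4-benzyl-3-(arylacetyl)oxazolidin-2-one from 24 | O=C1OC[C@@H](Cc2ccccc2)N1C(=O)Cc1cc([C@H]2OC[C@H]3[C@@H]2CO[C@@H]3c2cc(OC)c3c(c2)[C@@H](CO[Si](C)(C)C(C)(C)C)[C@@H](c2ccc(O[Si](C)(C)C(C)(C)C)c(OC)c2)O3)cc(OC)c1O[Si](C(C)C)(C(C)C)C(C)C | intermediate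
28 | 4-(tert-butyldimethylsilyloxy)-3-methoxybenzaldehyde | O=Cc1ccc(O[Si](C)(C)C(C)(C)C)c(OC)c1 | intermediate
29 | (R)-4-benzyl-3-[(2R,3R)-3-hydroxy-2-(ring B aryl)-3-(4-silyloxy-3-methoxyphenyl)propanoyl]oxazolidin-2-one | COc1cc([C@H](O)[C@H](C(=O)N2[C@H](Cc3ccccc3)COC2=O)c2cc([C@H]3OC[C@H]4[C@@H]3CO[C@@H]4c3cc(OC)c4c(c3)[C@@H](CO[Si](C)(C)C(C)(C)C)[C@@H](c3ccc(O[Si](C)(C)C(C)(C)C)c(OC)c3)O4)cc(OC)c2O[Si](C(C)C)(C(C)C)C(C)C)ccc1O[Si](C)(C)C(C)(C)C | intermediate
30 | (1R,2S)-1-(ring D aryl)-2-(ring B aryl)propane-1,3-diol | COc1cc([C@H](O)[C@H](CO)c2cc([C@H]3OC[C@H]4[C@@H]3CO[C@@H]4c3cc(OC)c4c(c3)[C@@H](CO[Si](C)(C)C(C)(C)C)[C@@H](c3ccc(O[Si](C)(C)C(C)(C)C)c(OC)c3)O4)cc(OC)c2O[Si](C(C)C)(C(C)C)C(C)C)ccc1O[Si](C)(C)C(C)(C)C | intermediate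
31 | primary tert-butyldimethylsilyl ether of 30 | COc1cc([C@H](O)[C@H](CO[Si](C)(C)C(C)(C)C)c2cc([C@H]3OC[C@H]4[C@@H]3CO[C@@H]4c3cc(OC)c4c(c3)[C@@H](CO[Si](C)(C)C(C)(C)C)[C@@H](c3ccc(O[Si](C)(C)C(C)(C)C)c(OC)c3)O4)cc(OC)c2O[Si](C(C)C)(C(C)C)C(C)C)ccc1O[Si](C)(C)C(C)(C)C | intermediate
32 | pentasilylated target, (S)-ketone | COc1cc(C(=O)[C@H](CO[Si](C)(C)C(C)(C)C)c2cc([C@H]3OC[C@H]4[C@@H]3CO[C@@H]4c3cc(OC)c4c(c3)[C@@H](CO[Si](C)(C)C(C)(C)C)[C@@H](c3ccc(O[Si](C)(C)C(C)(C)C)c(OC)c3)O4)cc(OC)c2O[Si](C(C)C)(C(C)C)C(C)C)ccc1O[Si](C)(C)C(C)(C)C | intermediate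
33 | CNP0174045.1 | COc1cc(C(=O)[C@H](CO)c2cc([C@H]3OC[C@H]4[C@@H]3CO[C@@H]4c3cc(OC)c4c(c3)[C@@H](CO)[C@@H](c3ccc(O)c(OC)c3)O4)cc(OC)c2O)ccc1O | target

## Step count and risks

Total: 27 steps. Longest linear sequence: 23 steps from vanillin (steps 1–5, 9–21, 23–27).

**Step 11 (key step).**
- What may go wrong: protodesilylation of the enol silanes in the aqueous Lewis-acidic medium may outrun C–C bond formation; the first-formed centre may enolise before the second addition; a mismatched second addition would lower the share of homochiral material; hemiketalisation and dehydration of the product may follow.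
- Fallback (known tandem conjugate addition–aldol on a chiral butenolide; sets out from 4 and 10, returns at 16): aldehyde 4 is converted with propane-1,3-dithiol and BF3·OEt2 into 2-ArB-1,3-dithiane F1 as the acyl anion precursor. After deprotonation with n-BuLi (THF, −78 °C) the carbanion adds to (5R)-5-[(1R,2S,5R)-menthyloxy]furan-2(5H)-one F2 anti to the menthyloxy group, and the lactone enolate is trapped by aldehyde 10 anti to the new substituent to give the trans,trans lactone adduct F3 as a carbinol mixture. Alkylative hydrolysis of the dithiane (MeI, CaCO3, aqueous MeCN) gives the keto lactone F4 without touching the acetal. LiAlH4 (THF, 0 °C) reduces ketone, lactone and acetal carbon and also cleaves the pivalate, giving the (2R,3R)-pentaol F5 with a free phenol on the benzyl ring. Its phenoxide alone is re-acylated (PivCl, aqueous NaOH/CH2Cl2) to give tetraol 16.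

**Step 13.**
- What may go wrong: slow ionisation at the bromine-bearing, twisted ring C; capture of a benzylic cation by the other benzylic hydroxyl instead of the primary one; trapping of one aryl group endo; loss of formaldehyde by fragmentation of the 1,3-diol cation.
- Fallback (carbinol configuration set by reagent, closure by substitution at the primary carbons; sets out from 15, returns at 17): Noyori transfer hydrogenation of 15 with RuCl(p-cymene)[(S,S)-TsDPEN] in HCO2H/Et3N gives the single (1S,2R,3R,4S)-tetraol F6 under catalyst control. Selective sulfonylation of the two primary hydroxyls (MsCl, pyridine, 0 °C) gives the primary bis(methanesulfonate) F7 in the flask, and displacement by the benzylic hydroxyls closes both rings with retention at C2 and C6 to give 17.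

**Step 16.**
- What may go wrong: poor discrimination of the two benzylic hydrogens by the catalyst, because the benzyloxy group is flanked by a methoxy group. Since the core is already enantiopure, this would show as contamination by a second cis diastereomer that is hard to separate. Some carbenoid may be lost to reaction at the allyl group.
- Fallback (enzymatic discrimination in place of catalyst control; sets out from 19, returns at 21): the insertion is run with the achiral catalyst Rh2(OPiv)4 for cis selectivity only, giving the cis ester F8 as both facial isomers of the dihydrobenzofuran. i-Bu2AlH reduction gives the corresponding diol pair F9 as two diastereomers. A lipase (Burkholderia cepacia lipase, vinyl acetate, t-BuOMe), which reads the configuration next to the primary hydroxyl, converts the unwanted isomer into its primary acetate F10 and leaves 21, which is separated from it.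

**Step 23.**
- What may go wrong: the enolate is flanked by the ortho triisopropylsilyloxy group and the aldehyde is electron-rich, so addition may be slow and reversible, with retro-aldol cleavage on work-up and erosion of syn selectivity.
- Fallback (α-centre set by auxiliary-controlled hydroxymethylation, ketone made by acyl substitution; sets out from 27, returns at 32): soft enolisation of 27 (TiCl4, i-Pr2NEt, CH2Cl2, 0 °C) and reaction with 1,3,5-trioxane/TiCl4 anti to the auxiliary benzyl group gives the (S)-α-hydroxymethyl imide F11 by direct hydroxymethylation. TBSCl/imidazole gives its silyl ether F12 in the usual way. LiSEt (THF, 0 °C) converts it into the S-ethyl thioester F13 with release of the auxiliary. Fukuyama coupling of F13 with [4-(tert-butyldimethylsilyloxy)-3-methoxyphenyl]zinc iodide F14 under PdCl2(PPh3)2 in toluene gives ketone 32 without the aldol, reduction and oxidation.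

**Step 27 (with step 26).**
- What may go wrong: enolisation of the α-aryl ketone by fluoride or the liberated phenoxides, causing epimerisation; once the β-oxygen is free, loss of formaldehyde by retro-aldol reaction or of water by elimination; cyclodehydration of the ortho phenol onto the ketone.
- Fallback (the order of unmasking and oxidation is reversed, so the ketone never meets fluoride; sets out from 31, returns at 33): all five silyl ethers of 31 are removed with TBAF at the alcohol oxidation level, where no enolisable centre exists, giving the free polyol F15 as the benzylic alcohol form of the target. Activated MnO2 in acetone then oxidises only the para-hydroxybenzylic secondary alcohol, leaving the primary alcohols alone, to give 33.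

## Further compounds

F1 | step 11 | 2-ArB-1,3-dithiane | C=CCc1cc(C2SCCCS2)cc(OC)c1O[Si](C(C)C)(C(C)C)C(C)C
F2 | step 11 | (5R)-5-[(1R,2S,5R)-menthyloxy]furan-2(5H)-one | O=C1C=C[C@H](O[C@@H]2C[C@H](C)CC[C@H]2C(C)C)O1
F3 | step 11 | (3S,4R,5R)-3-[hydroxy(ArC)methyl]-4-(2-ArB-1,3-dithian-2-yl)-5-menthyloxy-dihydrofuran-2-one | O=C1O[C@@H](O[C@@H]2C[C@H](C)CC[C@H]2C(C)C)[C@H](C2(SCCCS2)c2cc(CC=C)c(O[Si](C(C)C)(C(C)C)C(C)C)c(OC)c2)[C@H]1C(O)c1cc(Br)c(OCc2ccc(OC(=O)C(C)(C)C)c(OC)c2)c(OC)c1
F4 | step 11 | keto lactone from F3 (dithiane replaced by C=O) | O=C1O[C@@H](O[C@@H]2C[C@H](C)CC[C@H]2C(C)C)[C@H](C(=O)c2cc(CC=C)c(O[Si](C(C)C)(C(C)C)C(C)C)c(OC)c2)[C@H]1C(O)c1cc(Br)c(OCc2ccc(OC(=O)C(C)(C)C)c(OC)c2)c(OC)c1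
F5 | step 11 | (2R,3R)-pentaol, tetraol 16 with the pivalate cleaved to the free phenol | OC(c1cc(Br)c(OCc2ccc(O)c(OC)c2)c(OC)c1)[C@@H](CO)[C@H](CO)C(O)c1cc(CC=C)c(O[Si](C(C)C)(C(C)C)C(C)C)c(OC)c1
F6 | step 13 | (1S,2R,3R,4S)-1-ArC-4-ArB-2,3-bis(hydroxymethyl)butane-1,4-diol | O[C@H](c1cc(Br)c(OCc2ccc(OC(=O)C(C)(C)C)c(OC)c2)c(OC)c1)[C@@H](CO)[C@H](CO)[C@H](O)c1cc(CC=C)c(O[Si](C(C)C)(C(C)C)C(C)C)c(OC)c1
F7 | step 13 | primary bis(methanesulfonate) of F6 | O[C@H](c1cc(Br)c(OCc2ccc(OC(=O)C(C)(C)C)c(OC)c2)c(OC)c1)[C@@H](COS(C)(=O)=O)[C@H](COS(C)(=O)=O)[C@H](O)c1cc(CC=C)c(O[Si](C(C)C)(C(C)C)C(C)C)c(OC)c1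
F8 | step 16 | cis ester 20 as both facial isomers of the dihydrobenzofuran | C=CCc1cc([C@H]2OC[C@H]3[C@@H]2CO[C@@H]3c2cc(OC)c3c(c2)C(C(=O)OC)C(c2ccc(OC(=O)C(C)(C)C)c(OC)c2)O3)cc(OC)c1O[Si](C(C)C)(C(C)C)C(C)C
F9 | step 16 | diol 21 as both cis facial isomers of the dihydrobenzofuran | C=CCc1cc([C@H]2OC[C@H]3[C@@H]2CO[C@@H]3c2cc(OC)c3c(c2)C(CO)C(c2ccc(O)c(OC)c2)O3)cc(OC)c1O[Si](C(C)C)(C(C)C)C(C)C
F10 | step 16 | primary acetate of the (2R,3R)-dihydrobenzofuran diastereomer of 21 | C=CCc1cc([C@H]2OC[C@H]3[C@@H]2CO[C@@H]3c2cc(OC)c3c(c2)[C@H](COC(C)=O)[C@H](c2ccc(O)c(OC)c2)O3)cc(OC)c1O[Si](C(C)C)(C(C)C)C(C)C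
F11 | step 23 | (R)-4-benzyl-3-[(S)-3-hydroxy-2-(ring B aryl)propanoyl]oxazolidin-2-one | O=C1OC[C@@H](Cc2ccccc2)N1C(=O)[C@H](CO)c1cc([C@H]2OC[C@H]3[C@@H]2CO[C@@H]3c2cc(OC)c3c(c2)[C@@H](CO[Si](C)(C)C(C)(C)C)[C@@H](c2ccc(O[Si](C)(C)C(C)(C)C)c(OC)c2)O3)cc(OC)c1O[Si](C(C)C)(C(C)C)C(C)C
F12 | step 23 | tert-butyldimethylsilyl ether of F11 | O=C1OC[C@@H](Cc2ccccc2)N1C(=O)[C@H](CO[Si](C)(C)C(C)(C)C)c1cc([C@H]2OC[C@H]3[C@@H]2CO[C@@H]3c2cc(OC)c3c(c2)[C@@H](CO[Si](C)(C)C(C)(C)C)[C@@H](c2ccc(O[Si](C)(C)C(C)(C)C)c(OC)c2)O3)cc(OC)c1O[Si](C(C)C)(C(C)C)C(C)C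
F13 | step 23 | S-ethyl (S)-thioester from F12 | CCSC(=O)[C@H](CO[Si](C)(C)C(C)(C)C)c1cc([C@H]2OC[C@H]3[C@@H]2CO[C@@H]3c2cc(OC)c3c(c2)[C@@H](CO[Si](C)(C)C(C)(C)C)[C@@H](c2ccc(O[Si](C)(C)C(C)(C)C)c(OC)c2)O3)cc(OC)c1O[Si](C(C)C)(C(C)C)C(C)C
F14 | step 23 | [4-(tert-butyldimethylsilyloxy)-3-methoxyphenyl]zinc iodide | COc1cc([Zn]I)ccc1O[Si](C)(C)C(C)(C)C
F15 | step 27 | fully desilylated 31 (benzylic alcohol form of the target) | COc1cc([C@H](O)[C@H](CO)c2cc([C@H]3OC[C@H]4[C@@H]3CO[C@@H]4c3cc(OC)c4c(c3)[C@@H](CO)[C@@H](c3ccc(O)c(OC)c3)O4)cc(OC)c2O)ccc1O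
A1 | alternative 1 | (2R)-6-bromo-3-diazo-8-methoxy-2-[4-(tert-butyldimethylsilyloxy)-3-methoxyphenyl]chroman-4-one | Brc1cc(OC)c2c(c1)C(=O)C(=[N+]=[N-])[C@@H](c1ccc(O[Si](C)(C)C(C)(C)C)c(OC)c1)O2
A2 | alternative 1 | methyl cis-(2S,3R)-5-bromo-7-methoxy-2-[4-(tert-butyldimethylsilyloxy)-3-methoxyphenyl]-2,3-dihydrobenzofuran-3-carboxylate | Brc1cc(OC)c2c(c1)[C@@H](C(=O)OC)[C@@H](c1ccc(O[Si](C)(C)C(C)(C)C)c(OC)c1)O2
A3 | alternative 2 | (1R,5R)-3,7-dioxabicyclo[3.3.0]octane-2,6-diyl diacetate (bis-lactol diacetate) | CC(=O)OC1OC[C@H]2[C@@H]1COC2OC(C)=O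
A4 | alternative 2 | 2-allyl-6-methoxyphenol | C=CCc1cccc(OC)c1O
A5 | alternative 2 | 5,5'-diallylpinoresinol | C=CCc1cc([C@H]2OC[C@H]3[C@@H]2CO[C@@H]3c2cc(CC=C)c(O)c(OC)c2)cc(OC)c1O
A6 | alternative 3 | (E)-cinnamyl ether of the 1-aryl-2,3-epoxypropan-1-ol carrying the silylated dihydrobenzofuran (epoxide carbon unspecified) | COc1cc(/C=C/CO[C@@H](C2CO2)c2cc(OC)c3c(c2)[C@@H](CO[Si](C)(C)C(C)(C)C)[C@@H](c2ccc(O[Si](C)(C)C(C)(C)C)c(OC)c2)O3)cc(Br)c1O[Si](C)(C)C(C)(C)C
A7 | alternative 3 | ring B bromo furofuran carrying the silylated dihydrobenzofuran | COc1cc([C@H]2OC[C@H]3[C@@H]2CO[C@@H]3c2cc(OC)c3c(c2)[C@@H](CO[Si](C)(C)C(C)(C)C)[C@@H](c2ccc(O[Si](C)(C)C(C)(C)C)c(OC)c2)O3)cc(Br)c1O[Si](C)(C)C(C)(C)C
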